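**Retrosynthetic overview**

1. Ambrein (32) is cut at C11–C12 into the bicyclic C11 phenyl sulfone 23 and the (S,E)-allylic bromide 30; the cyclohexane ring of 30 is made on its own by an enzymatic monocyclisation of geranylacetone.
2. Sulfone 23 comes from the exocyclic-methylene decalin 18 (α-face epoxidation then hydride opening sets C8; the C6 acyl group is excised by decarboxylation), and 18 comes from allylsilane 17 by protodesilylation, which sets C9.
3. Allylsilane 17 comes from the acyclic trienimide 16 by an auxiliary-controlled intramolecular Diels–Alder reaction that closes rings A and B of the decalin together through the C5–C10 and C6–C7 bonds.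
4. Enabling feature: ring B (C5–C6–C7–C8–C9–C10) carries the C8 carbinol next to the C9 methine, the retron of a C8=C9 cyclohexene, so C7=C8–C9=C10 is a diene and C5=C6 a dienophile; C10 and C5 are also bridged by the four-carbon chain C1–C4 of ring A (gem-dimethyl at C4), which makes the [4+2] a type-1 cycloaddition of a 1,3,9-decatriene.
5. Trienimide 16 comes from aldehyde 11 and phosphonate 15; the tetrasubstituted C9=C10 alkene gets its geometry from enol tosylate 4 (ethyl acetoacetate + PhSCH2Cl) coupled with alkenol 6, and the 2-(silylmethyl)diene is made from the ester.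

Key step: step 10

**Remarks (assumptions)**
- Atom numbers C1–C12, C17 and C20 are the labdane/drimane positions of the bicyclic half: C4 gem-dimethyl, C5/C10 ring fusion, C8 carbinol, C17 its methyl, C9 side-chain carbon, C20 the angular methyl.
- Enolates and lithio-anions of numbered compounds are not numbered separately.
- An engineered squalene–hopene cyclase variant that stops after the first ring closure is assumed to be available as a whole-cell catalyst, and (E)-geranylacetone is used as the pure E isomer.

**Route**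

Step 1
Reactants: 1 ethyl acetoacetate; 2 chloromethyl phenyl sulfide
Product: 3 ethyl 3-oxo-2-[(phenylsulfanyl)methyl]butanoate (racemic)
Conditions: NaH (1.0 equiv), NaI (cat.), THF, 0 °C → rt; 1 in slight excess
Reagents that add atoms: none
Why: C-alkylation of the sodium enolate of a β-keto ester by an α-chloro sulfide (SN2 at an activated carbon) installs C11 with its sulfur handle, and the small excess of 1 limits dialkylation.

Step 2
Reactants: 3 ethyl 3-oxo-2-[(phenylsulfanyl)methyl]butanoate
Product: 4 ethyl (2Z)-3-{[(4-methylphenyl)sulfonyl]oxy}-2-[(phenylsulfanyl)methyl]but-2-enoate (tosyloxy trans to the ester, methyl cis to the ester)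
Conditions: TsCl, N-methylimidazole, Et3N, MeCN, 0 °C
Reagents that add atoms: p-toluenesulfonyl chloride, Cc1ccc(cc1)S(Cl)(=O)=O
Why: Stereoselective enol tosylation of an α-substituted β-keto ester under non-chelating amine conditions should trap the open enolate with OTs trans to the ester (lithium-chelate conditions give the other isomer), which fixes the C9=C10 geometry needed for the diene.

Step 3
Reactants: 5 2,2-dimethylpent-4-enal
Product: 6 2,2-dimethylpent-4-en-1-ol
Conditions: NaBH4, MeOH, 0 °C
Reagents that add atoms: none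
Why: Borohydride reduction of a non-enolisable aldehyde gives the neopentyl alcohol that later becomes C5.

Step 4
Reactants: 6 2,2-dimethylpent-4-en-1-ol; 4 enol tosylate
Product: 8 ethyl (2Z)-8-hydroxy-3,7,7-trimethyl-2-[(phenylsulfanyl)methyl]oct-2-enoate, via B-alkyl-9-BBN adduct 7 (not isolated)
Conditions: 9-BBN (2.2 equiv), THF, 0 °C → rt; then 4, Pd(OAc)2/SPhos (cat.), K3PO4, H2O, THF, 50 °C
Reagents that add atoms: none
Why: Anti-Markovnikov hydroboration of the terminal alkene followed by B-alkyl Suzuki–Miyaura coupling at the activated enol tosylate proceeds with retention of alkene geometry, so the C1–C5 chain ends up trans to the ester and cis to CH2SPh.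

Step 5
Reactants: 8 hydroxy enoate
Product: 10 (6Z)-2,2,6-trimethyl-7-[(phenylsulfanyl)methyl]-8-[(trimethylsilyl)methyl]nona-6,8-dien-1-ol, via bis(silylmethyl) carbinol 9 (not isolated)
Conditions: Me3SiCH2MgCl (5 equiv), anhydrous CeCl3, THF, −78 °C → rt; then SiO2, CH2Cl2
Reagents that add atoms: (trimethylsilyl)methylmagnesium chloride, C[Si](C)(C)C[Mg]Cl
Why: Cerium-mediated double 1,2-addition of the silylmethyl nucleophile to the ester and Peterson elimination of the tertiary β-hydroxysilane on silica is the established ester-to-2-(silylmethyl)allyl conversion, here giving the 2-(silylmethyl)-1,3-diene (C7 and C17) without touching the alkene geometry.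

Step 6
Reactants: 10 dienol
Product: 11 (6Z)-2,2,6-trimethyl-7-[(phenylsulfanyl)methyl]-8-[(trimethylsilyl)methyl]nona-6,8-dienal
Conditions: SO3·pyridine, DMSO, i-Pr2NEt, CH2Cl2, 0 °C
Reagents that add atoms: none
Why: Parikh–Doering oxidation is non-acidic and spares the sulfide, the allylsilane and the diene, and the α-quaternary aldehyde cannot epimerise or enolise.

Step 7
Reactants: 12 (4S)-4-benzyl-1,3-oxazolidin-2-one; 13 bromoacetyl bromide
Product: 14 (4S)-4-benzyl-3-(bromoacetyl)-1,3-oxazolidin-2-one
Conditions: n-BuLi, THF, −78 °C; then 13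
Reagents that add atoms: none
Why: N-Acylation of the lithiated oxazolidinone with an acyl bromide is standard and leaves the stereocentre untouched.

Step 8
Reactants: 14 bromoacetyl imide
Product: 15 diethyl {2-[(4S)-4-benzyl-2-oxo-1,3-oxazolidin-3-yl]-2-oxoethyl}phosphonate
Conditions: P(OEt)3, toluene, 80 °C
Reagents that add atoms: triethyl phosphite, CCOP(OCC)OCC
Why: Michaelis–Arbuzov reaction of an α-bromo imide gives the stabilised phosphonate.

Step 9
Reactants: 11 dienal; 15 phosphonate
Product: 16 (4S)-4-benzyl-3-{(2E,8Z)-4,4,8-trimethyl-9-[(phenylsulfanyl)methyl]-10-[(trimethylsilyl)methyl]undeca-2,8,10-trienoyl}-1,3-oxazolidin-2-one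
Conditions: LiCl, i-Pr2NEt, MeCN, rt
Reagents that add atoms: none
Why: Horner–Wadsworth–Emmons olefination under mild LiCl/amine conditions gives the E-enimide, and the bulky non-enolisable aldehyde reinforces E selectivity.

Step 10
Reactants: 16 trienimide
Product: 17 (4S)-4-benzyl-3-{[(1S,4aS,8aS)-4a,8,8-trimethyl-4-[(phenylsulfanyl)methyl]-3-[(trimethylsilyl)methyl]-1,2,4a,5,6,7,8,8a-octahydronaphthalen-1-yl]carbonyl}-1,3-oxazolidin-2-one (trans-fused; 10β-CH3, 5α-H, 6α-acyl, C8=C9)
Conditions: Me2AlCl (2.5 equiv), CH2Cl2, −30 → 0 °C; aqueous Rochelle-salt work-up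
Reagents that add atoms: none
Why: Me2AlCl in excess converts the imide into the cationic bidentate aluminium chelate (s-cis enoyl), a strongly LUMO-lowered dienophile that should undergo a concerted, asynchronous type-1 intramolecular Diels–Alder reaction with the s-cis C7=C8–C9=C10 diene, forming C5–C10 and C6–C7 suprafacially; the closest known reaction type is the Lewis-acid-promoted cycloaddition of N-trienoyl oxazolidinones (terminally activated decatrienes) to trans-octalins. Ring B (C5–C6–C7–C8–C9–C10) is closed by the [4+2] itself, and ring A (C10–C1–C2–C3–C4–C5) is closed at the same time as the fused six-membered tether ring through a chair-like arrangement of the C1–C4 chain, helped by the C4 gem-dimethyl group. The trans relation of C5–H and C10–CH3 follows from the endo transition state (acyl under the diene), which is favoured by the Lewis acid because the tether sits on the outer position of C10 and the dienophile is E; C6 follows from the E geometry and is deleted later. The absolute configuration comes from the auxiliary: in the chelate the (S)-benzyl group shields the Cα-Re face, so the diene adds to the Cα-Si/Cβ-Si face, which gives 5S,10S. The step needs endo over exo selectivity, one π-face, and cycloaddition in preference to Lewis-acid loss of the allylsilane; the chelated imide, the placement of tether and activator, and the aprotic, proton-scavenging alkylaluminium reagent are meant to secure these. The methyl group on the inner position of C10 slows the reaction but becomes the angular methyl group.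

Step 11
Reactants: 17 allylsilane adduct
Product: 18 (4S)-4-benzyl-3-{[(1S,4S,4aS,8aS)-4a,8,8-trimethyl-3-methylidene-4-[(phenylsulfanyl)methyl]decahydronaphthalen-1-yl]carbonyl}-1,3-oxazolidin-2-one (9α-H, 9β-CH2SPh, exocyclic C8=C17)
Conditions: CF3CO2H (3 equiv), CH2Cl2, −20 → 0 °C
Reagents that add atoms: none
Why: Protodesilylation of the allylsilane (SE2′) should deliver the proton axially to C9 from the α face, anti to the axial C10 methyl, setting C9 with the CH2SPh group equatorial (β), while loss of silicon from the β-silyl cation gives the exocyclic C8 methylene.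

Step 12
Reactants: 18 exocyclic alkene
Product: 19 (4S)-4-benzyl-3-{[8α,17-epoxy-11-(phenylsulfonyl)driman-6α-yl]carbonyl}-1,3-oxazolidin-2-one (spiro-oxirane at C8, oxygen on the α face)
Conditions: mCPBA (3.3 equiv), NaHCO3, CH2Cl2, 0 °C → rt
Reagents that add atoms: m-chloroperbenzoic acid, OOC(=O)c1cccc(Cl)c1
Why: The peracid oxidises the sulfide to the sulfone and epoxidises the exocyclic alkene (Prilezhaev) from the equatorial α face because the β face is blocked by the syn-axial C10 methyl, which places the C8 oxygen α as in the target.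

Step 13
Reactants: 19 epoxy sulfone imide
Product: 20 8α,17-epoxy-11-(phenylsulfonyl)drimane-6α-carboxylic acid
Conditions: LiOH, H2O2, THF/H2O, 0 °C; then Na2SO3, dilute HCl
Reagents that add atoms: hydrogen peroxide, OO
Why: Lithium hydroperoxide cleaves the hindered N-acyl oxazolidinone at the exocyclic carbonyl, releases the auxiliary for recovery, and leaves the epoxide and sulfone intact.

Step 14
Reactants: 20 carboxylic acid
Product: 22 8α,17-epoxy-11-(phenylsulfonyl)drimane, via Barton ester 21 (not isolated)
Conditions: 2-mercaptopyridine N-oxide, EDC, DMAP (cat.), CH2Cl2, dark, rt; then t-BuSH, hν (tungsten lamp), rt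
Reagents that add atoms: none
Why: Barton reductive decarboxylation replaces the C6 carboxyl by hydrogen through a secondary C6 radical that is not adjacent to the oxirane, so the activating group of the cycloaddition is removed without touching C5, C8, C9 or C10.

Step 15
Reactants: 22 epoxy sulfone
Product: 23 (1R,2R,4aS,8aS)-2,5,5,8a-tetramethyl-1-[(phenylsulfonyl)methyl]decahydronaphthalen-2-ol (8α-hydroxy-11-(phenylsulfonyl)drimane)
Conditions: LiEt3BH, THF, 0 °C → rt
Reagents that add atoms: none
Why: Hydride opens the 1,1-disubstituted epoxide by SN2 attack at the CH2 carbon, which turns C17 into the C8 methyl and leaves the C8–O bond, and hence the 8α-hydroxyl configuration, unchanged.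

Step 16
Reactants: 24 (E)-geranylacetone
Product: 25 (S)-4-(2,2-dimethyl-6-methylidenecyclohexyl)butan-2-one ((S)-γ-dihydroionone)
Conditions: engineered squalene–hopene cyclase variant (class II terpene cyclase, E. coli whole cells), citrate buffer pH 6, cyclodextrin, 30 °C
Reagents that add atoms: none
Why: The cyclase protonates the terminal alkene of the chair-folded substrate, closes the six-membered ring and deprotonates the methyl group to the exocyclic alkene, a monocyclisation reported for this substrate class, with the S centre set by the active site.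

Step 17
Reactants: 25 (S)-γ-dihydroionone
Product: 27 (S)-2-(but-3-yn-1-yl)-1,1-dimethyl-3-methylidenecyclohexane, via enol phosphate 26 (not isolated)
Conditions: LDA (1.05 equiv), THF, −78 °C; ClP(O)(OEt)2; then LDA (2.3 equiv), −78 °C → rt
Reagents that add atoms: none
Why: Kinetic enolisation at the methyl group, O-phosphorylation and base-induced elimination convert the methyl ketone into the terminal alkyne, and the remote ring stereocentre is not enolisable.

Step 18
Reactants: 27 terminal alkyne
Product: 29 (2E)-5-[(1S)-2,2-dimethyl-6-methylidenecyclohexyl]-3-methylpent-2-en-1-ol, via alkenylalane 28 (not isolated)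
Conditions: AlMe3, Cp2ZrCl2 (cat.), CH2Cl2, 0 °C → rt; then n-BuLi, THF, −78 °C; (CH2O)n, rt
Reagents that add atoms: trimethylaluminium, C[Al](C)C; formaldehyde (as paraformaldehyde), C=O
Why: Negishi zirconium-catalysed carboalumination adds methyl and aluminium syn across the alkyne (methyl to the internal carbon), and the derived alanate is hydroxymethylated with retention, so the trisubstituted C13=C14 alkene is formed as the E isomer only; the 1,1-disubstituted ring alkene does not react.

Step 19
Reactants: 29 allylic alcohol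
Product: 30 (S)-2-[(3E)-5-bromo-3-methylpent-3-en-1-yl]-1,1-dimethyl-3-methylidenecyclohexane
Conditions: CBr4, PPh3, CH2Cl2, 0 °C
Reagents that add atoms: carbon tetrabromide, BrC(Br)(Br)Br
Why: Appel bromination of a primary allylic alcohol proceeds by SN2 under neutral conditions without allylic transposition or isomerisation of either alkene.

Step 20
Reactants: 23 hydroxy sulfone; 30 allylic bromide
Product: 31 11-(phenylsulfonyl)ambrein (mixture of C11 epimers)
Conditions: n-BuLi (2.2 equiv), THF/DMPU, −78 °C; then 30, −78 → −30 °C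
Reagents that add atoms: none
Why: The alkoxide/α-sulfonyl carbanion dianion is C-alkylated at C11 by the primary allylic bromide (SN2), the classical terpenoid sulfone coupling, forming C11–C12 without touching the E-alkene; the new C11 centre is removed in the next step.

Step 21
Reactants: 31 alkylated sulfone
Product: 32 ambrein
Conditions: 6% Na(Hg), Na2HPO4, MeOH/THF, −20 → 0 °C
Reagents that add atoms: none
Why: Reductive desulfonylation by electron transfer cleaves the C11–S bond; the sulfone is homoallylic, so neither alkene can migrate, and the tertiary alcohol is inert.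

**Compound list**

1 | ethyl acetoacetate | CCOC(=O)CC(C)=O | starting material
2 | chloromethyl phenyl sulfide | ClCSc1ccccc1 | starting material
3 | ethyl 3-oxo-2-[(phenylsulfanyl)methyl]butanoate (racemic) | CCOC(=O)C(CSc1ccccc1)C(C)=O | intermediate
4 | ethyl (2Z)-3-(tosyloxy)-2-[(phenylsulfanyl)methyl]but-2-enoate (OTs trans to ester) | CCOC(=O)/C(CSc1ccccc1)=C(\C)OS(=O)(=O)c1ccc(C)cc1 | intermediate
5 | 2,2-dimethylpent-4-enal | C=CCC(C)(C)C=O | starting material
6 | 2,2-dimethylpent-4-en-1-ol | C=CCC(C)(C)CO | intermediate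
7 | 9-(5-hydroxy-4,4-dimethylpentyl)-9-borabicyclo[3.3.1]nonane (not isolated) | OCC(C)(C)CCCB1C2CCCC1CCC2 | intermediate
8 | ethyl (2Z)-8-hydroxy-3,7,7-trimethyl-2-[(phenylsulfanyl)methyl]oct-2-enoate (methyl cis to ester) | CCOC(=O)/C(CSc1ccccc1)=C(\C)CCCC(C)(C)CO | intermediate
9 | (6Z)-2,2,6-trimethyl-7-[(phenylsulfanyl)methyl]-9-(trimethylsilyl)-8-[(trimethylsilyl)methyl]non-6-ene-1,8-diol (not isolated) | C[Si](C)(C)CC(O)(C[Si](C)(C)C)/C(CSc1ccccc1)=C(\C)CCCC(C)(C)CO | intermediate
10 | (6Z)-2,2,6-trimethyl-7-[(phenylsulfanyl)methyl]-8-[(trimethylsilyl)methyl]nona-6,8-dien-1-ol | C=C(C[Si](C)(C)C)/C(CSc1ccccc1)=C(\C)CCCC(C)(C)CO | intermediate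
11 | (6Z)-2,2,6-trimethyl-7-[(phenylsulfanyl)methyl]-8-[(trimethylsilyl)methyl]nona-6,8-dienal | C=C(C[Si](C)(C)C)/C(CSc1ccccc1)=C(\C)CCCC(C)(C)C=O | intermediate
12 | (4S)-4-benzyl-1,3-oxazolidin-2-one | O=C1N[C@@H](Cc2ccccc2)CO1 | starting material
13 | bromoacetyl bromide | BrCC(Br)=O | starting material
14 | (4S)-4-benzyl-3-(bromoacetyl)-1,3-oxazolidin-2-one | O=C(CBr)N1[C@@H](Cc2ccccc2)COC1=O | intermediate
15 | diethyl {2-[(4S)-4-benzyl-2-oxo-1,3-oxazolidin-3-yl]-2-oxoethyl}phosphonate | CCOP(=O)(CC(=O)N1[C@@H](Cc2ccccc2)COC1=O)OCC | intermediate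
16 | (4S)-4-benzyl-3-{(2E,8Z)-4,4,8-trimethyl-9-[(phenylsulfanyl)methyl]-10-[(trimethylsilyl)methyl]undeca-2,8,10-trienoyl}-1,3-oxazolidin-2-one | C=C(C[Si](C)(C)C)/C(CSc1ccccc1)=C(\C)CCCC(C)(C)/C=C/C(=O)N1[C@@H](Cc2ccccc2)COC1=O | intermediate
17 | trans-octalin cycloadduct (10β-CH3, 5α-H, 6α-acyl imide, C8=C9, C8 CH2SiMe3, C9 CH2SPh) | C[Si](C)(C)CC1=C(CSc2ccccc2)[C@@]3(C)CCCC(C)(C)[C@@H]3[C@@H](C(=O)N4[C@@H](Cc5ccccc5)COC4=O)C1 | intermediate
18 | 6α-acyl imide of 11-(phenylsulfanyl)drim-8(17)-ene (9α-H) | c1ccccc1SC[C@@H]2[C@@]3(C)CCCC(C)(C)[C@@H]3[C@@H](C(=O)N4[C@@H](Cc5ccccc5)COC4=O)CC2=C | intermediate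
19 | 6α-acyl imide of 8α,17-epoxy-11-(phenylsulfonyl)drimane | O=S(=O)(c1ccccc1)C[C@@H]2[C@@]3(C)CCCC(C)(C)[C@@H]3[C@@H](C(=O)N4[C@@H](Cc5ccccc5)COC4=O)C[C@]26CO6 | intermediate
20 | 8α,17-epoxy-11-(phenylsulfonyl)drimane-6α-carboxylic acid | O=S(=O)(c1ccccc1)C[C@@H]2[C@@]3(C)CCCC(C)(C)[C@@H]3[C@@H](C(=O)O)C[C@]24CO4 | intermediate
21 | 2-thioxopyridin-1(2H)-yl ester of acid 20 (not isolated) | O=S(=O)(c1ccccc1)C[C@@H]2[C@@]3(C)CCCC(C)(C)[C@@H]3[C@@H](C(=O)On4ccccc4=S)C[C@]25CO5 | intermediate
22 | 8α,17-epoxy-11-(phenylsulfonyl)drimane | O=S(=O)(c1ccccc1)C[C@@H]2[C@@]3(C)CCCC(C)(C)[C@@H]3CC[C@]24CO4 | intermediate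
23 | (1R,2R,4aS,8aS)-2,5,5,8a-tetramethyl-1-[(phenylsulfonyl)methyl]decahydronaphthalen-2-ol | O=S(=O)(c1ccccc1)C[C@@H]2[C@@]3(C)CCCC(C)(C)[C@@H]3CC[C@@]2(C)O | intermediate
24 | (E)-geranylacetone | CC(=O)CC/C=C(\C)CCC=C(C)C | starting material
25 | (S)-4-(2,2-dimethyl-6-methylidenecyclohexyl)butan-2-one | C=C1CCCC(C)(C)[C@@H]1CCC(C)=O | intermediate
26 | diethyl 4-[(1S)-2,2-dimethyl-6-methylidenecyclohexyl]but-1-en-2-yl phosphate (not isolated) | C=C1CCCC(C)(C)[C@@H]1CCC(=C)OP(=O)(OCC)OCC | intermediate
27 | (S)-2-(but-3-yn-1-yl)-1,1-dimethyl-3-methylidenecyclohexane | C=C1CCCC(C)(C)[C@@H]1CCC#C | intermediate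
28 | (E)-alkenyl(dimethyl)alane from 27 (not isolated) | C=C1CCCC(C)(C)[C@@H]1CC/C(C)=C/[Al](C)C | intermediate
29 | (2E)-5-[(1S)-2,2-dimethyl-6-methylidenecyclohexyl]-3-methylpent-2-en-1-ol | C=C1CCCC(C)(C)[C@@H]1CC/C(C)=C/CO | intermediate
30 | (S)-2-[(3E)-5-bromo-3-methylpent-3-en-1-yl]-1,1-dimethyl-3-methylidenecyclohexane | C=C1CCCC(C)(C)[C@@H]1CC/C(C)=C/CBr | intermediate
31 | 11-(phenylsulfonyl)ambrein (C11 epimers) | C=C1CCCC(C)(C)[C@@H]1CC/C(C)=C/CC([C@@H]2[C@@]3(C)CCCC(C)(C)[C@@H]3CC[C@@]2(C)O)S(=O)(=O)c1ccccc1 | intermediate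
32 | ambrein | C=C1CCCC(C)(C)[C@@H]1CC/C(C)=C/CC[C@@H]1[C@@]2(C)CCCC(C)(C)[C@@H]2CC[C@@]1(C)O | target

**Step count**

Total: 21 steps. Longest linear sequence: 14 steps (1, 2, 4, 5, 6, 9, 10, 11, 12, 13, 14, 15, 20, 21).

**Three steps most likely to fail, with fallbacks**

Step 10 (key cycloaddition). The tetrasubstituted diene must reach the s-cis form with a methyl group inside, and the first bond joins a fully substituted carbon to a neopentyl carbon, so cycloaddition may be slow. During that time the Lewis acid may ionise or protodesilylate the allylsilane/allyl sulfide array, or π-facial and endo control may erode. The fallback replaces auxiliary/Lewis-acid control by secondary-amine iminium catalysis; it sets out from aldehyde 11 and returns at epoxy sulfone 22. Wittig reaction of 11 with (triphenylphosphoranylidene)acetaldehyde would give (2E,8Z)-4,4,8-trimethyl-9-[(phenylsulfanyl)methyl]-10-[(trimethylsilyl)methyl]undeca-2,8,10-trienal F1. An imidazolidinone-catalysed intramolecular Diels–Alder reaction of F1 ((2S,5S)-5-benzyl-2-tert-butyl-3-methylimidazolidin-4-one·TFA, wet MeCN; the E-iminium ion is shielded on its Cα-Re face, and no Lewis acid is present) should give the trans-fused 6α-formyl octalin allylsilane F2. Protodesilylation with TFA as in step 11 gives 6α-formyl-11-(phenylsulfanyl)drim-8(17)-ene F3, Tsuji–Wilkinson decarbonylation with stoichiometric RhCl(PPh3)3 gives 11-(phenylsulfanyl)drim-8(17)-ene F4, and mCPBA as in step 12 converts F4 into 22.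

Step 5 (ester to silylmethyl diene). The second addition of the silylmethyl nucleophile to the hindered, conjugated ester may stall through enolisation of the intermediate α-silyl ketone, or the elimination may lose the wrong group. The fallback builds the allylsilane by cross-coupling instead of carbonyl addition; it sets out from 8 and returns at 10. Silylation (Et3SiCl, imidazole) gives the triethylsilyl ether of 8 F5; (trimethylsilyl)methyllithium followed by methanol converts the ester into methyl ketone F6; kinetic deprotonation (KHMDS, −78 °C) and PhNTf2 give the 2-triflyloxy diene F7; palladium-catalysed Kumada coupling with Me3SiCH2MgCl gives the O-triethylsilyl ether of 10 F8; and buffered TBAF/AcOH removes the O-silyl group to give 10.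

Step 2 (enol tosylate geometry). Tosylation may partly go through the chelated enolate, or the enolate may lose thiophenoxide by retro-thia-Michael reaction, so the alkene geometry on which the diene depends would be eroded and carried through the stereoretentive coupling. The fallback uses chelation control with the chain already on the ketone side; it sets out from 1, replaces steps 2–4 and returns at 8. DIBAL reduction of commercial ethyl 4-bromo-2,2-dimethylbutanoate gives 4-bromo-2,2-dimethylbutan-1-ol F9, which is silylated to its tert-butyldimethylsilyl ether F10. The dianion of 1 (NaH, then n-BuLi) is alkylated at its terminal carbon by F10 to give ethyl 8-(tert-butyldimethylsilyloxy)-7,7-dimethyl-3-oxooctanoate F11, and C-alkylation with 2 (NaH) gives the 2-[(phenylsulfanyl)methyl] β-keto ester F12. The chelated sodium enolate and diethyl chlorophosphate give the enol phosphate with phosphate cis to the ester F13, lithium dimethylcuprate replaces phosphate by methyl with retention to give the silyl ether of 8 F14, and TBAF gives 8.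

**Further compounds**

F1 | step 10 | (2E,8Z)-4,4,8-trimethyl-9-[(phenylsulfanyl)methyl]-10-[(trimethylsilyl)methyl]undeca-2,8,10-trienal | C=C(C[Si](C)(C)C)/C(CSc1ccccc1)=C(\C)CCCC(C)(C)/C=C/C=O
F2 | step 10 | trans-fused 6α-formyl octalin allylsilane (10β-CH3, 5α-H, C8=C9) | C[Si](C)(C)CC1=C(CSc2ccccc2)[C@@]3(C)CCCC(C)(C)[C@@H]3[C@@H](C=O)C1
F3 | step 10 | 6α-formyl-11-(phenylsulfanyl)drim-8(17)-ene | c1ccccc1SC[C@@H]2[C@@]3(C)CCCC(C)(C)[C@@H]3[C@@H](C=O)CC2=C
F4 | step 10 | 11-(phenylsulfanyl)drim-8(17)-ene | c1ccccc1SC[C@@H]2[C@@]3(C)CCCC(C)(C)[C@@H]3CCC2=C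
F5 | step 5 | ethyl (2Z)-3,7,7-trimethyl-2-[(phenylsulfanyl)methyl]-8-(triethylsilyloxy)oct-2-enoate | CCOC(=O)/C(CSc1ccccc1)=C(\C)CCCC(C)(C)CO[Si](CC)(CC)CC
F6 | step 5 | (3Z)-4,8,8-trimethyl-3-[(phenylsulfanyl)methyl]-9-(triethylsilyloxy)non-3-en-2-one | CC(=O)/C(CSc1ccccc1)=C(\C)CCCC(C)(C)CO[Si](CC)(CC)CC
F7 | step 5 | (3Z)-4,8,8-trimethyl-3-[(phenylsulfanyl)methyl]-9-(triethylsilyloxy)nona-1,3-dien-2-yl trifluoromethanesulfonate | C=C(OS(=O)(=O)C(F)(F)F)/C(CSc1ccccc1)=C(\C)CCCC(C)(C)CO[Si](CC)(CC)CC
F8 | step 5 | O-triethylsilyl ether of dienol 10 | C=C(C[Si](C)(C)C)/C(CSc1ccccc1)=C(\C)CCCC(C)(C)CO[Si](CC)(CC)CC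
F9 | step 2 | 4-bromo-2,2-dimethylbutan-1-ol | OCC(C)(C)CCBr
F10 | step 2 | (4-bromo-2,2-dimethylbutoxy)(tert-butyl)dimethylsilane | CC(C)(C)[Si](C)(C)OCC(C)(C)CCBr
F11 | step 2 | ethyl 8-(tert-butyldimethylsilyloxy)-7,7-dimethyl-3-oxooctanoate | CCOC(=O)CC(=O)CCCC(C)(C)CO[Si](C)(C)C(C)(C)C
F12 | step 2 | ethyl 8-(tert-butyldimethylsilyloxy)-7,7-dimethyl-3-oxo-2-[(phenylsulfanyl)methyl]octanoate | CCOC(=O)C(CSc1ccccc1)C(=O)CCCC(C)(C)CO[Si](C)(C)C(C)(C)C
F13 | step 2 | ethyl 8-(tert-butyldimethylsilyloxy)-3-(diethoxyphosphoryloxy)-7,7-dimethyl-2-[(phenylsulfanyl)methyl]oct-2-enoate (phosphate cis to ester) | CCOC(=O)/C(CSc1ccccc1)=C(/CCCC(C)(C)CO[Si](C)(C)C(C)(C)C)OP(=O)(OCC)OCC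
F14 | step 2 | ethyl (2Z)-8-(tert-butyldimethylsilyloxy)-3,7,7-trimethyl-2-[(phenylsulfanyl)methyl]oct-2-enoate | CCOC(=O)/C(CSc1ccccc1)=C(\C)CCCC(C)(C)CO[Si](C)(C)C(C)(C)C
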